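**Plan**

- Retrosynthesis (locants of the 6-oxabicyclo[3.2.1]octan-7-one core: C1 = quaternary carbonyl-bearing bridgehead, C2 = CHMe, C5 = O-bearing bridgehead, C8 = one-carbon bridge). First the C1–CH2 bond of the butenolide arm is cut back to a C1 carboxylic acid. Then the C1–C8 bond and the C5–O6 bond are cut in one operation, which opens both bridges to an acyclic 5-alkyl Meldrum's acid carrying a (Z)-1,3-diene. Last come the C2–CH3 bond and the two C–C bonds at the central diene carbon.
- Enabling feature: the γ-lactone ring O6–C7(=O)–C1–C8–C5 holds a carboxyl-bearing quaternary carbon (C1) 1,3 to a tertiary, allylic C–O carbon (C5, isopropenyl-substituted). This is the retron of an oxidative lactone annulation of a malonyl radical onto the C8=C5 bond of a 1,3-diene. The isopropenyl group is the half of the diene that is left over, and the second carboxyl of the malonyl unit is the handle that later becomes the arm.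
- Forward: dichloro-olefination of methyl 4-oxobutanoate, two stereospecific couplings (alkylzinc trans, isopropenyl cis to the ester chain) to the (Z)-diene, aldehyde release, Knoevenagel condensation, asymmetric conjugate methylation. The radical–polar cascade then closes the carbocycle (C1–C8) and at once the lactone (O6–C5). The freed bridgehead acid is exchanged for vinyl, and the vinyl group is joined to 3-bromobutenolide.
- Stereochemistry: C2 comes from the catalytic asymmetric methyl addition. C8 comes from the alkene geometry in a chair transition state with equatorial methyl. C1 and C5 are fixed together because only the axial carbonyl of the symmetric dioxanedione can bridge. The later substitution at bridgehead C1 is retentive by geometry.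

Key step: step 7

Remark: in step 6 the phosphoramidite antipode is the one that delivers methyl to the alkylidene face giving the (R) centre; compounds 1, 3, 5, 8 and 14 are taken as catalogue materials.

**Route**

Step 1
Reactants: 1 methyl 4-oxobutanoate
Product: 2 methyl 5,5-dichloropent-4-enoate
Conditions: PPh3, CCl4, THF, 65 °C
Reagents that add atoms: carbon tetrachloride, ClC(Cl)(Cl)Cl
Why: Phosphine–CCl4 gem-dichloro-olefination (the dichloro variant of the Corey–Fuchs/Ramirez reaction), in which the ylide Ph3P=CCl2 formed in the flask olefinates the unhindered aldehyde in a Wittig step while the ester is inert.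

Step 2
Reactants: 2 methyl 5,5-dichloropent-4-enoate; 3 [2-(1,3-dioxolan-2-yl)ethyl]zinc bromide
Product: 4 methyl (4Z)-5-chloro-7-(1,3-dioxolan-2-yl)hept-4-enoate
Conditions: PdCl2(DPEphos) (5 mol%), THF/DMF, 23 °C
Reagents that add atoms: none
Why: Negishi coupling of a 1,1-dichloroalkene, in which zerovalent palladium inserts into the less hindered C–Cl bond trans to the alkyl chain, so the alkyl group enters trans to the ester chain and the remaining chlorine stays cis to it; ester and acetal tolerate the organozinc.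

Step 3
Reactants: 4 methyl (4Z)-5-chloro-7-(1,3-dioxolan-2-yl)hept-4-enoate; 5 4,4,5,5-tetramethyl-2-(prop-1-en-2-yl)-1,3,2-dioxaborolane
Product: 6 methyl (4Z)-5-[2-(1,3-dioxolan-2-yl)ethyl]-6-methylhepta-4,6-dienoate
Conditions: Pd(PtBu3)2 (5 mol%), K3PO4, THF/H2O, 50 °C
Reagents that add atoms: none
Why: Suzuki–Miyaura coupling of the alkenyl chloride under a bulky trialkylphosphine complex of zerovalent palladium should proceed with retention, so the isopropenyl group ends cis to the ester chain and gives the (Z)-1,3-diene that the key step needs.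

Step 4
Reactants: 6 methyl (4Z)-5-[2-(1,3-dioxolan-2-yl)ethyl]-6-methylhepta-4,6-dienoate
Product: 7 methyl (4Z)-6-methyl-5-(3-oxopropyl)hepta-4,6-dienoate
Conditions: 2 M HCl (aq.), THF, 23 °C
Reagents that add atoms: water, O
Why: Acid-catalysed acetal hydrolysis, with dilute acid at room temperature expected to leave the trisubstituted diene and the methyl ester untouched.

Step 5
Reactants: 7 methyl (4Z)-6-methyl-5-(3-oxopropyl)hepta-4,6-dienoate; 8 2,2-dimethyl-1,3-dioxane-4,6-dione (Meldrum's acid)
Product: 9 methyl (4Z)-5-[3-(2,2-dimethyl-4,6-dioxo-1,3-dioxan-5-ylidene)propyl]-6-methylhepta-4,6-dienoate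
Conditions: ethylenediammonium diacetate (5 mol%), CH2Cl2, 4 Å MS, 0 °C, used crude
Reagents that add atoms: none
Why: Knoevenagel condensation of the aldehyde with the strongly C–H-acidic dioxanedione under mild ammonium carboxylate catalysis; the symmetric acceptor has no E/Z issue, and the alkylidene is used at once to avoid self-addition.

Step 6
Reactants: 9 methyl (4Z)-5-[3-(2,2-dimethyl-4,6-dioxo-1,3-dioxan-5-ylidene)propyl]-6-methylhepta-4,6-dienoate
Product: 10 methyl (4Z)-5-[(3R)-3-(2,2-dimethyl-4,6-dioxo-1,3-dioxan-5-yl)butyl]-6-methylhepta-4,6-dienoate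
Conditions: Me2Zn, Cu(OTf)2 (5 mol%), BINOL-derived N,N-bis(1-phenylethyl)phosphoramidite (10 mol%), DME, −40 → 0 °C; then aq. HCl
Reagents that add atoms: dimethylzinc, C[Zn]C
Why: Copper-catalysed asymmetric conjugate addition of a dialkylzinc to an alkylidene Meldrum's acid, in which the chiral copper–phosphoramidite complex delivers methyl to one face of the symmetric acceptor and so sets the (R) methyl-bearing centre (C2 of the core), while the regenerated dioxanedione C–H is the handle for step 7.

Step 7
Reactants: 10 methyl (4Z)-5-[(3R)-3-(2,2-dimethyl-4,6-dioxo-1,3-dioxan-5-yl)butyl]-6-methylhepta-4,6-dienoate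
Product: 11 (1R,2R,5S,8R)-8-(3-methoxy-3-oxopropyl)-2-methyl-7-oxo-5-(prop-1-en-2-yl)-6-oxabicyclo[3.2.1]octane-1-carboxylic acid
Conditions: Mn(OAc)3·2H2O (2.2 equiv), Cu(OAc)2·H2O (20 mol%), AcOH, 23–40 °C
Reagents that add atoms: none
Why: Trivalent manganese oxidises the dioxanedione enolate to the tertiary malonyl radical, which adds to the substituted terminus of the diene (C1–C8 bond); divalent copper then oxidises the allyl radical to the allyl cation, which is captured at its tertiary end (C5) by the axial dioxanedione carbonyl, and the resulting cation collapses with water of the hydrate to the γ-lactone, acetone and the free C1 acid. The closest known reaction type is the Mn(OAc)3/Cu(OAc)2 oxidative free-radical cyclisation of unsaturated 1,3-dicarbonyl compounds with lactone termination, that is, the oxidative γ-lactone annulation of malonyl radicals onto 1,3-dienes. The carbocycle closes by 6-endo-trig radical addition and the lactone by 5-exo-trig attack of oxygen on the allyl cation. C8 is set in a chair-like transition state with the C2 methyl equatorial, in which the (Z)-alkene geometry places the ester chain equatorial and cis to the methyl; C1 becomes stereogenic only when one of its two identical carbonyls lactonises, and since only the axial one can reach the cation, C1 and C5 are fixed together as the cis bridge. Six-membered closure should prevail because attack at C8 gives an allyl radical while C5 is fully substituted, the dioxanedione C–H (pKa about 5) is the only site trivalent manganese can enolise, and the symmetric malonyl unit removes any facial question at C1.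

Step 8
Reactants: 11 (1R,2R,5S,8R)-8-(3-methoxy-3-oxopropyl)-2-methyl-7-oxo-5-(prop-1-en-2-yl)-6-oxabicyclo[3.2.1]octane-1-carboxylic acid
Product: 12 1,3-dioxoisoindolin-2-yl (1S,2R,5S,8R)-8-(3-methoxy-3-oxopropyl)-2-methyl-7-oxo-5-(prop-1-en-2-yl)-6-oxabicyclo[3.2.1]octane-1-carboxylate
Conditions: N-hydroxyphthalimide, DIC, DMAP (cat.), CH2Cl2, 23 °C
Reagents that add atoms: N-hydroxyphthalimide, O=C1c2ccccc2C(=O)N1O
Why: Carbodiimide (Steglich-type) esterification gives the redox-active ester; the bridgehead acid should not decarboxylate thermally because the enol would be a bridgehead alkene (the change of the C1 descriptor is only a priority change).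

Step 9
Reactants: 12 1,3-dioxoisoindolin-2-yl (1S,2R,5S,8R)-8-(3-methoxy-3-oxopropyl)-2-methyl-7-oxo-5-(prop-1-en-2-yl)-6-oxabicyclo[3.2.1]octane-1-carboxylate
Product: 13 methyl 3-[(1R,2R,5S,8R)-1-ethenyl-2-methyl-7-oxo-5-(prop-1-en-2-yl)-6-oxabicyclo[3.2.1]octan-8-yl]propanoate
Conditions: CH2=CHMgBr + ZnCl2 (THF, 0 °C), then 12, Ni(acac)2 (10 mol%), 2,2'-bipyridine (10 mol%), THF/DMF, 23 °C
Reagents that add atoms: vinylmagnesium bromide (source of the vinyl group, used as vinylzinc chloride), C=C[Mg]Br
Why: Nickel-catalysed decarboxylative alkenylation (Negishi-type coupling of a redox-active ester), in which single-electron reduction by low-valent nickel releases CO2 and the bridgehead C1 radical that is captured and coupled with the vinyl group; the cage allows bond formation only on the exo face, so C1 keeps its configuration.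

Step 10
Reactants: 13 methyl 3-[(1R,2R,5S,8R)-1-ethenyl-2-methyl-7-oxo-5-(prop-1-en-2-yl)-6-oxabicyclo[3.2.1]octan-8-yl]propanoate; 14 3-bromofuran-2(5H)-one
Product: 16 methyl 3-[(1R,2R,5S,8R)-2-methyl-7-oxo-1-[2-(2-oxo-2,5-dihydrofuran-3-yl)ethyl]-5-(prop-1-en-2-yl)-6-oxabicyclo[3.2.1]octan-8-yl]propanoate (CNP0209666.1), via B-alkyl-9-BBN adduct 15 (not isolated)
Conditions: 9-BBN, THF, 0 → 23 °C; then 14, PdCl2(dppf) (5 mol%), AsPh3, Cs2CO3, DMF/H2O, 23 °C
Reagents that add atoms: none
Why: Hydroboration followed by B-alkyl Suzuki–Miyaura coupling, in which 9-BBN should add anti-Markovnikov to the mono-substituted vinyl group in preference to the isopropenyl group flanked by a quaternary carbon, and the primary alkylborane couples with the α-bromo enoate at room temperature under mild base without touching the stereocentres.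

**Compound list**

1 | methyl 4-oxobutanoate | COC(=O)CCC=O | starting material
2 | methyl 5,5-dichloropent-4-enoate | COC(=O)CCC=C(Cl)Cl | intermediate
3 | [2-(1,3-dioxolan-2-yl)ethyl]zinc bromide | Br[Zn]CCC1OCCO1 | starting material
4 | methyl (4Z)-5-chloro-7-(1,3-dioxolan-2-yl)hept-4-enoate | COC(=O)CC/C=C(\Cl)CCC1OCCO1 | intermediate
5 | 4,4,5,5-tetramethyl-2-(prop-1-en-2-yl)-1,3,2-dioxaborolane | CC(=C)B1OC(C)(C)C(C)(C)O1 | starting material
6 | methyl (4Z)-5-[2-(1,3-dioxolan-2-yl)ethyl]-6-methylhepta-4,6-dienoate | COC(=O)CC/C=C(\C(C)=C)CCC1OCCO1 | intermediate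
7 | methyl (4Z)-6-methyl-5-(3-oxopropyl)hepta-4,6-dienoate | COC(=O)CC/C=C(\C(C)=C)CCC=O | intermediate
8 | 2,2-dimethyl-1,3-dioxane-4,6-dione (Meldrum's acid) | CC1(C)OC(=O)CC(=O)O1 | starting material
9 | methyl (4Z)-5-[3-(2,2-dimethyl-4,6-dioxo-1,3-dioxan-5-ylidene)propyl]-6-methylhepta-4,6-dienoate | COC(=O)CC/C=C(\C(C)=C)CCC=C1C(=O)OC(C)(C)OC1=O | intermediate
10 | methyl (4Z)-5-[(3R)-3-(2,2-dimethyl-4,6-dioxo-1,3-dioxan-5-yl)butyl]-6-methylhepta-4,6-dienoate | COC(=O)CC/C=C(\C(C)=C)CC[C@@H](C)C1C(=O)OC(C)(C)OC1=O | intermediate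
11 | (1R,2R,5S,8R)-8-(3-methoxy-3-oxopropyl)-2-methyl-7-oxo-5-(prop-1-en-2-yl)-6-oxabicyclo[3.2.1]octane-1-carboxylic acid | C=C(C)[C@@]12CC[C@@H](C)[C@@](C(=O)O)(C(=O)O1)[C@H]2CCC(=O)OC | intermediate
12 | 1,3-dioxoisoindolin-2-yl (1S,2R,5S,8R)-8-(3-methoxy-3-oxopropyl)-2-methyl-7-oxo-5-(prop-1-en-2-yl)-6-oxabicyclo[3.2.1]octane-1-carboxylate | C=C(C)[C@@]12CC[C@@H](C)[C@@](C(=O)ON3C(=O)c4ccccc4C3=O)(C(=O)O1)[C@H]2CCC(=O)OC | intermediate
13 | methyl 3-[(1R,2R,5S,8R)-1-ethenyl-2-methyl-7-oxo-5-(prop-1-en-2-yl)-6-oxabicyclo[3.2.1]octan-8-yl]propanoate | C=C(C)[C@@]12CC[C@@H](C)[C@@](C=C)(C(=O)O1)[C@H]2CCC(=O)OC | intermediate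
14 | 3-bromofuran-2(5H)-one | O=C1OCC=C1Br | starting material
15 | methyl 3-{(1R,2R,5S,8R)-1-[2-(9-borabicyclo[3.3.1]nonan-9-yl)ethyl]-2-methyl-7-oxo-5-(prop-1-en-2-yl)-6-oxabicyclo[3.2.1]octan-8-yl}propanoate | C=C(C)[C@@]12CC[C@@H](C)[C@@](CCB3C4CCCC3CCC4)(C(=O)O1)[C@H]2CCC(=O)OC | intermediate
16 | methyl 3-[(1R,2R,5S,8R)-2-methyl-7-oxo-1-[2-(2-oxo-2,5-dihydrofuran-3-yl)ethyl]-5-(prop-1-en-2-yl)-6-oxabicyclo[3.2.1]octan-8-yl]propanoate | C=C(C)[C@@]12CC[C@@H](C)[C@@](CCC3=CCOC3=O)(C(=O)O1)[C@H]2CCC(=O)OC | target

**Step count and risks**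

Total steps: 10. Longest linear sequence: 10 steps (from 1).

Steps most likely to fail:

1. Step 7. The malonyl radical may attack the unsubstituted diene terminus (seven-membered closure), a boat-like transition state may erode the facial selectivity at C8, or acetate may intercept the allyl cation before the carbonyl bridges.

2. Step 9. The hindered bridgehead radical, which lies next to the lactone carbonyl, may be reduced or abstract hydrogen faster than nickel captures it, or the organozinc may attack the activated ester. The fallback keeps the carboxyl carbon, sets out from 11 and comes back at 13. The acid is converted ((COCl)2, cat. DMF, CH2Cl2) into methyl 3-[(1S,2R,5S,8R)-1-(chlorocarbonyl)-2-methyl-7-oxo-5-(prop-1-en-2-yl)-6-oxabicyclo[3.2.1]octan-8-yl]propanoate F1. Reduction with LiAlH(OtBu)3 (THF, −78 °C) gives the non-enolisable aldehyde methyl 3-[(1R,2R,5S,8R)-1-formyl-2-methyl-7-oxo-5-(prop-1-en-2-yl)-6-oxabicyclo[3.2.1]octan-8-yl]propanoate F2. Wittig methylenation (Ph3P=CH2, THF, −78 → 0 °C) then returns to 13.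

3. Step 10. The isopropenyl group may be hydroborated competitively, or the bromobutenolide may decompose under base (or the borane protodeboronate) before transmetalation. The fallback builds the butenolide by olefination and isomerisation, sets out from 13 and comes back at 16. Aldehyde-selective Wacker oxidation of the mono-substituted vinyl group (PdCl2(PhCN)2, CuCl2·2H2O, AgNO2, tBuOH/MeNO2, O2) gives methyl 3-[(1R,2R,5S,8R)-2-methyl-7-oxo-1-(2-oxoethyl)-5-(prop-1-en-2-yl)-6-oxabicyclo[3.2.1]octan-8-yl]propanoate F3. Wittig olefination with 3-(triphenylphosphoranylidene)oxolan-2-one (toluene, 80 °C) gives methyl 3-[(1R,2R,5S,8R)-2-methyl-7-oxo-1-[(2E)-2-(2-oxooxolan-3-ylidene)ethyl]-5-(prop-1-en-2-yl)-6-oxabicyclo[3.2.1]octan-8-yl]propanoate F4. RhCl3·3H2O-catalysed migration of the exocyclic double bond into the lactone ring (EtOH, 80 °C) gives 16; the isopropenyl group has no allylic ring hydrogen and cannot migrate.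

Further compounds
F1 | step 9 | methyl 3-[(1S,2R,5S,8R)-1-(chlorocarbonyl)-2-methyl-7-oxo-5-(prop-1-en-2-yl)-6-oxabicyclo[3.2.1]octan-8-yl]propanoate | C=C(C)[C@@]12CC[C@@H](C)[C@@](C(=O)Cl)(C(=O)O1)[C@H]2CCC(=O)OC
F2 | step 9 | methyl 3-[(1R,2R,5S,8R)-1-formyl-2-methyl-7-oxo-5-(prop-1-en-2-yl)-6-oxabicyclo[3.2.1]octan-8-yl]propanoate | C=C(C)[C@@]12CC[C@@H](C)[C@@](C=O)(C(=O)O1)[C@H]2CCC(=O)OC
F3 | step 10 | methyl 3-[(1R,2R,5S,8R)-2-methyl-7-oxo-1-(2-oxoethyl)-5-(prop-1-en-2-yl)-6-oxabicyclo[3.2.1]octan-8-yl]propanoate | C=C(C)[C@@]12CC[C@@H](C)[C@@](CC=O)(C(=O)O1)[C@H]2CCC(=O)OC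
F4 | step 10 | methyl 3-[(1R,2R,5S,8R)-2-methyl-7-oxo-1-[(2E)-2-(2-oxooxolan-3-ylidene)ethyl]-5-(prop-1-en-2-yl)-6-oxabicyclo[3.2.1]octan-8-yl]propanoate | C=C(C)[C@@]12CC[C@@H](C)[C@@](C/C=C3/C(=O)OCC3)(C(=O)O1)[C@H]2CCC(=O)OC
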